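**Plan**

1. Retrosynthesis: the phenol O–H is masked as an acetate, which is removed last. The C6–C7 bond of the nonadecyl chain (numbered from the ester oxygen; C13–C14 from the methyl end) is then cut into two primary alkyl radicals. Each radical is traced back to a carboxylic acid: tetradecanoic acid and 7-{[3-(4-acetoxyphenyl)propanoyl]oxy}heptanoic acid. The latter is cut at its alkyl C–O ester bond into phloretic acid and tert-butyl 7-bromoheptanoate.
2. Forward: carboxylate O-alkylation, phenol acetylation, tert-butyl ester cleavage, anodic mixed Kolbe decarboxylative cross-coupling that completes the C19 chain, then selective aminolysis of the aryl acetate.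
3. Enabling feature: the bond lies in an unbranched polymethylene stretch. Both carbons are primary CH2 groups flanked only by CH2, and the nearest heteroatom (the ester O) sits five C–C bonds away. Each carbon is therefore the unstabilised primary radical left when CO2 leaves a plain alkanoic acid, and such radicals dimerise rather than oxidise further. The only anodically sensitive site, the electron-rich 4-hydroxyphenyl ring, is switched off as its aryl acetate.
4. Stereochemistry: the target has no stereocentre and no stereogenic double bond, so the single-enantiomer requirement is met trivially and no stereocontrol is needed.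

Key step: step 4

**Route**

Step 1
Reactants: 1 3-(4-hydroxyphenyl)propanoic acid (phloretic acid); 2 tert-butyl 7-bromoheptanoate
Product: 3 tert-butyl 7-{[3-(4-hydroxyphenyl)propanoyl]oxy}heptanoate
Conditions: KHCO3 (1.2 equiv), KI (cat.), DMF, 50 °C
Reagents that add atoms: none
Why: Carboxylate O-alkylation (SN2 at the primary bromide, Finkelstein-assisted); bicarbonate deprotonates only the carboxylic acid and not the phenol, so the alkyl ester should form without aryl ether formation.

Step 2
Reactants: 3 tert-butyl 7-{[3-(4-hydroxyphenyl)propanoyl]oxy}heptanoate
Product: 4 tert-butyl 7-{[3-(4-acetoxyphenyl)propanoyl]oxy}heptanoate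
Conditions: Ac2O (1.3 equiv), pyridine, DMAP (cat.), CH2Cl2, 0 °C → rt
Reagents that add atoms: acetic anhydride, CC(=O)OC(C)=O
Why: DMAP-catalysed O-acetylation of the phenol; it turns the easily oxidised phenol into an electron-poor aryl ester that should tolerate the anode in step 4.

Step 3
Reactants: 4 tert-butyl 7-{[3-(4-acetoxyphenyl)propanoyl]oxy}heptanoate
Product: 5 7-{[3-(4-acetoxyphenyl)propanoyl]oxy}heptanoic acid
Conditions: TFA/CH2Cl2 (1:3), rt; co-evaporation with toluene
Reagents that add atoms: none
Why: Acidolysis of the tert-butyl ester with loss of isobutene (E1); the primary alkyl ester and the aryl acetate are stable to anhydrous TFA.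

Step 4
Reactants: 5 7-{[3-(4-acetoxyphenyl)propanoyl]oxy}heptanoic acid; 6 tetradecanoic acid (myristic acid, 4 equiv)
Product: 9 nonadecyl 3-(4-acetoxyphenyl)propanoate, via tridecyl radical 7 (not isolated), via 6-acyloxyhexyl radical 8 (not isolated)
Conditions: undivided cell, Pt anode/Pt cathode, KOH (5–10 mol % of total acid), MeOH–hexane (3:1), 45–50 °C, constant current ca. 0.2 A cm−2, stopped while the electrolyte is still weakly acidic
Reagents that add atoms: none
Why: Mixed (crossed) Kolbe electrolysis: the carboxylates of 5 and 6 are each oxidised by one electron at the platinum anode, the acyloxy radicals lose CO2 at once, and the primary radicals 7 and 8, formed side by side in the electrode layer at high current density, combine to the new CH2–CH2 bond while the cathode reduces the acid protons to H2 and so regenerates carboxylate. The closest known reaction type is the crossed Kolbe coupling of a fatty acid with an ω-functionalised alkanoic acid (half-ester or acyloxy acid), the classical like-polarity way to long chains. No ring is closed and no stereocentre is formed, so no stereocontrol is involved. Cross- over homo-coupling is only statistical and is secured by the fourfold excess of the cheap acid 6, the by-products hexacosane (non-polar) and the symmetrical C12 diester (more polar) being removable by chromatography. Radical coupling over further oxidation to cations (Hofer–Moest path) is secured by both radicals being unbranched primary alkyl radicals without α- or β-heteroatom, by smooth Pt, high current density and the weakly acidic medium, which also keeps methoxide from building up and transesterifying the esters. Carboxylate discharge over arene oxidation is secured by the aryl acetate, which lowers the electron density of the only oxidisable ring, and by the carboxylate layer that covers the anode.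

Step 5
Reactants: 9 nonadecyl 3-(4-acetoxyphenyl)propanoate
Product: 10 nonadecyl 3-(4-hydroxyphenyl)propanoate
Conditions: pyrrolidine (3 equiv), THF, 0 °C → rt; aq. citric acid work-up
Reagents that add atoms: none
Why: Chemoselective aminolysis of the activated aryl acetate (phenoxide leaving group) by a secondary amine; the unactivated primary alkyl ester should not undergo aminolysis at room temperature.

**Compound list**

1 | 3-(4-hydroxyphenyl)propanoic acid (phloretic acid) | O=C(O)CCc1ccc(O)cc1 | starting material
2 | tert-butyl 7-bromoheptanoate | CC(C)(C)OC(=O)CCCCCCBr | starting material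
3 | tert-butyl 7-{[3-(4-hydroxyphenyl)propanoyl]oxy}heptanoate | CC(C)(C)OC(=O)CCCCCCOC(=O)CCc1ccc(O)cc1 | intermediate
4 | tert-butyl 7-{[3-(4-acetoxyphenyl)propanoyl]oxy}heptanoate | CC(C)(C)OC(=O)CCCCCCOC(=O)CCc1ccc(OC(C)=O)cc1 | intermediate
5 | 7-{[3-(4-acetoxyphenyl)propanoyl]oxy}heptanoic acid | OC(=O)CCCCCCOC(=O)CCc1ccc(OC(C)=O)cc1 | intermediate
6 | tetradecanoic acid (myristic acid) | CCCCCCCCCCCCCC(=O)O | starting material
7 | tridecyl radical | CCCCCCCCCCCC[CH2] | intermediate
8 | 6-{[3-(4-acetoxyphenyl)propanoyl]oxy}hexyl radical | [CH2]CCCCCOC(=O)CCc1ccc(OC(C)=O)cc1 | intermediate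
9 | nonadecyl 3-(4-acetoxyphenyl)propanoate | CCCCCCCCCCCCCCCCCCCOC(=O)CCc1ccc(OC(C)=O)cc1 | intermediate
10 | nonadecyl 3-(4-hydroxyphenyl)propanoate | CCCCCCCCCCCCCCCCCCCOC(=O)CCc1ccc(O)cc1 | target

**Summary**

Total step count: 5. Longest linear sequence: 5 steps (1 → 3 → 4 → 5 → 9 → 10).

Steps most likely to fail:

Step 4. The waxy hydrocarbon and product may passivate the anode, the radicals may be oxidised on to cations, the aryl ring may be attacked anodically, or too much of 5 may be lost to homocoupling. Fallback from 5 to 9 by a nickel-catalysed decarboxylative coupling instead of electrolysis: condensation of 5 with N-hydroxyphthalimide (DIC, DMAP cat., CH2Cl2) should give the redox-active ester 1,3-dioxoisoindolin-2-yl 7-{[3-(4-acetoxyphenyl)propanoyl]oxy}heptanoate F1. Zinc insertion into commercial 1-bromotridecane (Zn dust, LiCl, THF) should give tridecylzinc bromide F2. Decarboxylative alkyl–alkyl Negishi-type coupling of F1 with F2 (NiCl2·glyme, 2,2'-bipyridine, THF/DMF, rt) should form the same bond and return to 9.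

Step 1. The phenol may be O-alkylated in competition, or the SN2 displacement may be sluggish. Fallback from 1 to 4 by acyl substitution instead of carboxylate alkylation: acetylation of 1 (Ac2O, pyridine, then aqueous work-up) should give 3-(4-acetoxyphenyl)propanoic acid F3. Steglich esterification of F3 with commercial tert-butyl 7-hydroxyheptanoate (EDC·HCl, DMAP, CH2Cl2) should arrive directly at 4.

Step 5. The amine may attack the nonadecyl ester, or acetate cleavage may stay incomplete. Fallback from 9 to 10 by full cleavage and selective re-esterification: saponification of both esters of 9 (LiOH, THF/MeOH/H2O, then acidification) should give nonadecan-1-ol F4 together with 1. Fischer esterification of 1 with F4 (TsOH cat., toluene, Dean–Stark), under which the phenol is not acylated, should give 10.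

**Further compounds**

F1 | step 4 | 1,3-dioxoisoindolin-2-yl 7-{[3-(4-acetoxyphenyl)propanoyl]oxy}heptanoate | O=C(CCCCCCOC(=O)CCc1ccc(OC(C)=O)cc1)ON1C(=O)c2ccccc2C1=O
F2 | step 4 | tridecylzinc bromide | CCCCCCCCCCCCC[Zn]Br
F3 | step 1 | 3-(4-acetoxyphenyl)propanoic acid | CC(=O)Oc1ccc(CCC(=O)O)cc1
F4 | step 5 | nonadecan-1-ol | CCCCCCCCCCCCCCCCCCCO
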